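**Retrosynthetic overview**
1. Ester 1 already holds the arene and the future carbinol carbon; no ring is formed anywhere in the route.
2. Both C–CH2O bonds of the 2-arylglycerol core are cut back to the ester carbon of 1 and two hydroxymethyl carbanions (polarity-reversed formaldehyde). These are delivered as dilithiated methanol 3 from stannane 2, and the mono-adduct 4 is passed through in the same flask to give triol 5.
3. The two primary ester C–O bonds are cut last: 5 plus acid chloride 6, through mono-ester 7, gives target 8.

Assumption: the target has no stereocentre (the carbinol carbon carries two identical CH2OC(O)iPr arms), so it is achiral and no stereocontrol is needed.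

**Step 1**
Reactants: 1 methyl 2-methoxy-4-methylbenzoate; 2 (tributylstannyl)methanol
Product: 5 2-(2-methoxy-4-methylphenyl)propane-1,2,3-triol, via dilithiated methanol 3 (not isolated), via α-lithiooxy ketone 4 (not isolated)
Conditions: 2 (5 equiv), n-BuLi (10 equiv), hexane, 0 °C → rt; then THF, 1, −78 → 0 °C; aq NH4Cl
Reagents that add atoms: (tributylstannyl)methanol (2), CCCC[Sn](CCCC)(CCCC)CO
Why: Proposed new method: O-deprotonation and then tin–lithium exchange of 2 gives the hydroxymethyl d1 nucleophile 3, which should add to the ester carbonyl of 1, lose methoxide to give the chelation-activated ketone 4 (slow to enolise because that would create an enediolate dianion) and add a second time, the closest known reactions being the 1,2-addition of this same reagent to aldehydes and ketones to give 1,2-diols and the ordinary double addition of organolithiums to esters; no stereocentre is created because the two new arms are identical.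

**Step 2**
Reactants: 5 2-(2-methoxy-4-methylphenyl)propane-1,2,3-triol; 6 2-methylpropanoyl chloride
Product: 8 2-hydroxy-2-(2-methoxy-4-methylphenyl)propane-1,3-diyl bis(2-methylpropanoate), via mono-isobutyrate 7 (not isolated)
Conditions: 6 (2.2 equiv), pyridine (3 equiv), CH2Cl2, −20 → 0 °C
Reagents that add atoms: 2-methylpropanoyl chloride (6), CC(C)C(Cl)=O
Why: Acid chloride/pyridine O-acylation is much faster at the two unhindered primary hydroxyls than at the hindered tertiary benzylic hydroxyl, so 2.2 equiv at low temperature should stop at the 1,3-diester, and the racemic mono-ester 7 converges on achiral 8.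

**Compound list**
1 | methyl 2-methoxy-4-methylbenzoate | COC(=O)c1ccc(C)cc1OC | starting material
2 | (tributylstannyl)methanol | CCCC[Sn](CCCC)(CCCC)CO | starting material
3 | dilithiated methanol (lithium lithiomethanolate, LiCH2OLi) | [Li]CO[Li] | intermediate
4 | lithium 2-(2-methoxy-4-methylphenyl)-2-oxoethan-1-olate | COc1cc(C)ccc1C(=O)CO[Li] | intermediate
5 | 2-(2-methoxy-4-methylphenyl)propane-1,2,3-triol (achiral) | COc1cc(C)ccc1C(O)(CO)CO | intermediate
6 | 2-methylpropanoyl chloride (isobutyryl chloride) | CC(C)C(Cl)=O | starting material
7 | 2,3-dihydroxy-2-(2-methoxy-4-methylphenyl)propyl 2-methylpropanoate (racemic) | COc1cc(C)ccc1C(O)(CO)COC(=O)C(C)C | intermediate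
8 | 2-hydroxy-2-(2-methoxy-4-methylphenyl)propane-1,3-diyl bis(2-methylpropanoate) (achiral) | COc1cc(C)ccc1C(O)(COC(=O)C(C)C)COC(=O)C(C)C | target

**Total step count:** 2
**Longest linear sequence:** 2

**Steps most likely to fail**
The route has only two steps, so the ranking covers step 1 twice (two separable failure modes, each with its own fallback) and step 2 once.

First, step 1, formation and reactivity of 3: the dianion may form incompletely or react sluggishly as a suspension. The fallback sets out from 1 and comes back at 5, and swaps the tin-derived dianion for a silicon-masked hydroxymethyl nucleophile that is unmasked by oxidation. (Chloromethyl)dimethyl(propan-2-yloxy)silane and Mg in THF give {[dimethyl(propan-2-yloxy)silyl]methyl}magnesium chloride F1. Adding F1 to 1 with anhydrous CeCl3 (THF, −78 → 0 °C), to suppress enolisation of the α-silyl ketone, gives 2-(2-methoxy-4-methylphenyl)-1,3-bis[dimethyl(propan-2-yloxy)silyl]propan-2-ol F2. Tamao oxidation of crude F2 (30% H2O2, KF, KHCO3, THF/MeOH, rt) gives 5.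

Second, step 1, the second addition: the sequence may stop at 4 if the ketone enolises instead of adding. The fallback sets out from 4 and comes back at 7, and builds the third carbon by olefination and dihydroxylation instead of a second carbanion addition. Aqueous work-up gives 2-hydroxy-1-(2-methoxy-4-methylphenyl)ethan-1-one F3. Acylation with 6/pyridine gives 2-(2-methoxy-4-methylphenyl)-2-oxoethyl 2-methylpropanoate F4. Takai–Lombardo methylenation (Zn, CH2Br2, TiCl4, THF/CH2Cl2), which is non-basic and leaves esters alone, gives 2-(2-methoxy-4-methylphenyl)prop-2-en-1-yl 2-methylpropanoate F5. Upjohn dihydroxylation (cat. K2OsO4·2H2O, NMO, acetone/H2O) gives 7, which is then acylated with 6 as in the second half of step 2.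

Third, step 2: acylation may run on to the tertiary hydroxyl or stall at 7. The fallback sets out from 5 and comes back at 8, and replaces chemical acylation with enzymatic acylation. Immobilised Candida antarctica lipase B (Novozym 435) with isobutyric anhydride in MTBE at 30–40 °C acylates only the primary hydroxyls, passing through 7, and cannot touch the tertiary one.

**Further compounds**
F1 | step 1 | {[dimethyl(propan-2-yloxy)silyl]methyl}magnesium chloride | CC(C)O[Si](C)(C)C[Mg]Cl
F2 | step 1 | 2-(2-methoxy-4-methylphenyl)-1,3-bis[dimethyl(propan-2-yloxy)silyl]propan-2-ol | COc1cc(C)ccc1C(O)(C[Si](C)(C)OC(C)C)C[Si](C)(C)OC(C)C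
F3 | step 1 | 2-hydroxy-1-(2-methoxy-4-methylphenyl)ethan-1-one | COc1cc(C)ccc1C(=O)CO
F4 | step 1 | 2-(2-methoxy-4-methylphenyl)-2-oxoethyl 2-methylpropanoate | COc1cc(C)ccc1C(=O)COC(=O)C(C)C
F5 | step 1 | 2-(2-methoxy-4-methylphenyl)prop-2-en-1-yl 2-methylpropanoate | COc1cc(C)ccc1C(=C)COC(=O)C(C)C
F0 | step 2 | none | none
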